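Numbering follows the isoflavanone (O1, C2, C3, C4, C4a–C8a; ring B primed). Retrosynthetically the three phenols become benzyl ethers, C4=O goes back to C4H2 and C2H2 to a lactone C2=O. Ring C of the resulting 3-aryl-dihydrocoumarin is then cut at C3–C4 and O1–C2.
Enabling feature: in ring C, C4 sits on C4a next to the O1-bearing C8a, so ring A plus C4 is an o-quinone methide, tamed by the C5 and C7 oxygens. C2–C3 with ring B on C3 is an arylacetic acid enolate, so the fragments pair as a four-atom and a two-atom partner.
Forward: rings A and B are bought (a gallate and a benzaldehyde). Ring A is degraded to a symmetric phenol and sulfonylmethylated, and ring B is homologated by one carbon. Ring C, the only ring made, closes in the annulation.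
Ring C then stays closed: C2 is lowered (lactone, lactol, CH2), C4 is raised (CH2, CHOH, C=O), and hydrogenolysis frees the phenols.
C3, the only stereocentre, is set (R) by the chiral isothiourea bound to the enolate. Later steps are run cold and neutral or acidic so that C3 is not enolised.

Key step: step 9

Assumption: (2S,3R)-HyperBTM is assigned from the accepted shielding model of the catalyst-bound enolate. If the sense of induction proved opposite, the (2R,3S) antipode would be used with nothing else changed.

Step 1
Reactants: 1 methyl 3,5-dihydroxy-4-methoxybenzoate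
Product: 2 methyl 3,5-bis(benzyloxy)-4-methoxybenzoate
Conditions: BnBr (2.4 equiv), K2CO3, DMF, 60 °C
Reagents that add atoms: benzyl bromide, BrCc1ccccc1
Why: Williamson etherification, in which K2CO3 deprotonates only the two equivalent phenols and benzyl bromide alkylates them while the methyl ester and the aryl methyl ether stay untouched.

Step 2
Reactants: 2 methyl 3,5-bis(benzyloxy)-4-methoxybenzoate
Product: 3 [3,5-bis(benzyloxy)-4-methoxyphenyl]methanol
Conditions: LiAlH4, THF, 0 °C to rt
Reagents that add atoms: none
Why: Hydride reduction of an aromatic ester to the benzylic alcohol, to which aryl benzyl and methyl ethers are inert.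

Step 3
Reactants: 3 [3,5-bis(benzyloxy)-4-methoxyphenyl]methanol
Product: 4 3,5-bis(benzyloxy)-4-methoxybenzaldehyde
Conditions: MnO2, CH2Cl2, rt
Reagents that add atoms: none
Why: Heterogeneous MnO2 oxidation is selective for benzylic alcohols and stops at the aldehyde.

Step 4
Reactants: 4 3,5-bis(benzyloxy)-4-methoxybenzaldehyde
Product: 6 3,5-bis(benzyloxy)-4-methoxyphenol, via aryl formate 5 (not isolated)
Conditions: mCPBA, CH2Cl2, 0 °C to rt; then K2CO3 (cat.), MeOH, rt
Reagents that add atoms: m-chloroperbenzoic acid (mCPBA), OOC(=O)c1cccc(Cl)c1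
Why: Baeyer–Villiger (Dakin-type) oxidation, in which the electron-rich trialkoxyaryl group of the Criegee adduct migrates in preference to hydride and the aryl formate is then cleaved by mild transesterification with methanol.

Step 5
Reactants: 6 3,5-bis(benzyloxy)-4-methoxyphenol; 7 formaldehyde; 8 sodium p-toluenesulfinate
Product: 9 3,5-bis(benzyloxy)-4-methoxy-2-(tosylmethyl)phenol
Conditions: aq. 7 (1.0 equiv), 8 (1.5 equiv), HCO2H, EtOH–H2O, rt
Reagents that add atoms: none
Why: Mannich-type three-component sulfonylmethylation as used for activated phenols and naphthols: with para blocked by OMe and the two free ortho positions equivalent, hydroxymethylation gives one regioisomer, whose benzylic cation is captured by the soft sulfinate sulfur faster than by a second arene, while limiting formaldehyde holds back a second substitution.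

Step 6
Reactants: 10 3-hydroxy-4,5-dimethoxybenzaldehyde
Product: 11 3-(benzyloxy)-4,5-dimethoxybenzaldehyde
Conditions: BnBr (1.2 equiv), K2CO3, DMF, 50 °C
Reagents that add atoms: benzyl bromide, BrCc1ccccc1
Why: Williamson etherification of the single phenol, with the non-enolisable aldehyde unaffected by carbonate.

Step 7
Reactants: 11 3-(benzyloxy)-4,5-dimethoxybenzaldehyde
Product: 12 1-(benzyloxy)-2,3-dimethoxy-5-(2-methoxyethenyl)benzene (E/Z mixture)
Conditions: Ph3P+CH2OMe Cl−, KOt-Bu, THF, 0 °C to rt
Reagents that add atoms: (methoxymethyl)triphenylphosphonium chloride, COC[P+](c1ccccc1)(c1ccccc1)c1ccccc1.[Cl-]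
Why: Wittig olefination with the non-stabilised methoxymethylene ylide adds the missing carbon, and the alkene geometry is irrelevant because both isomers hydrolyse to the same aldehyde.

Step 8
Reactants: 12 1-(benzyloxy)-2,3-dimethoxy-5-(2-methoxyethenyl)benzene
Product: 14 [3-(benzyloxy)-4,5-dimethoxyphenyl]acetic acid, via arylacetaldehyde 13 (not isolated)
Conditions: 2 M HCl (cat.), THF, rt; then NaClO2, NaH2PO4, 2-methyl-2-butene, t-BuOH–H2O, 0 °C to rt
Reagents that add atoms: water, O; sodium chlorite, [Na+].[O-]Cl=O
Why: Acid hydrolysis of the enol ether followed by Pinnick oxidation of the crude, self-condensation-prone arylacetaldehyde, with the alkene scavenger removing HOCl before it can chlorinate the electron-rich ring.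

Step 9
Reactants: 9 3,5-bis(benzyloxy)-4-methoxy-2-(tosylmethyl)phenol; 14 [3-(benzyloxy)-4,5-dimethoxyphenyl]acetic acid
Product: 17 (3R)-5,7-bis(benzyloxy)-3-[3-(benzyloxy)-4,5-dimethoxyphenyl]-6-methoxychroman-2-one, via mixed pivalic anhydride 15 (not isolated), via o-quinone methide 16 (not isolated)
Conditions: 14 (1.5 equiv), t-BuCOCl, i-Pr2NEt, CH2Cl2, 0 °C; then 9, (2S,3R)-HyperBTM (10 mol %), i-Pr2NEt, −20 °C
Reagents that add atoms: none
Why: Pivaloyl chloride turns 14 into anhydride 15, which acylates the isothiourea nitrogen; deprotonation gives the planar (Z)-ammonium enolate locked by a 1,5-O···S contact, while the amine deprotonates 9 and the electron-rich phenoxide expels sulfinate to give methide 16. The enolate attacks through C3 at the exocyclic methide carbon (Michael addition, C3–C4 bond, driven by re-aromatisation of ring A), and the released C8a phenoxide closes ring C by 6-exo-trig attack on the acyl-ammonium carbonyl (O1–C2 bond), which frees the catalyst. The closest known reaction is the isothiourea- or carbene-catalysed Michael addition–lactonisation (formal [4+2]) of arylacetic-acid-derived enolates with o-quinone methides generated in situ, which gives 3,4-dihydrocoumarins. C3 is the only new stereocentre and is controlled by the catalyst: the pseudo-axial C2-phenyl group of (2S,3R)-HyperBTM covers one enolate face, so the methide carbon is taken up on the open Re face and C3 becomes R. Cross-annulation must win over self-condensation of 16 and over O-acylation of 9: the C5 and C7 alkoxy donors stabilise 16, reversible re-addition of sulfinate keeps its concentration low, loss of sulfinate from the phenoxide is unimolecular and fast, and the unsubstituted methide carbon is the only soft electrophilic site, so no regiochemical or second stereochemical issue arises. The α-aryl lactone must also keep its configuration, which the hindered amine as sole base, the low temperature, a cold acidic work-up and immediate use in step 10 are meant to secure.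

Step 10
Reactants: 17 (3R)-5,7-bis(benzyloxy)-3-[3-(benzyloxy)-4,5-dimethoxyphenyl]-6-methoxychroman-2-one
Product: 18 (3R)-5,7-bis(benzyloxy)-3-[3-(benzyloxy)-4,5-dimethoxyphenyl]-6-methoxychroman-2-ol (mixture of C2 anomers)
Conditions: DIBAL-H (1.1 equiv), CH2Cl2, −78 °C; Rochelle salt work-up
Reagents that add atoms: none
Why: Partial lactone reduction with DIBAL-H stops at the lactol because the aluminium hemiacetal persists at −78 °C, the non-basic hydride leaves C3–H alone, and the new C2 centre (anomer mixture) is erased in step 11.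

Step 11
Reactants: 18 (3R)-5,7-bis(benzyloxy)-3-[3-(benzyloxy)-4,5-dimethoxyphenyl]-6-methoxychroman-2-ol
Product: 19 (3R)-5,7-bis(benzyloxy)-3-[3-(benzyloxy)-4,5-dimethoxyphenyl]-6-methoxychromane
Conditions: Et3SiH (5 equiv), BF3·OEt2, CH2Cl2, −78 to −40 °C
Reagents that add atoms: none
Why: Ionic reduction of a lactol (Lewis acid/silane), in which BF3 ionises the anomeric hydroxyl to the O1-stabilised oxocarbenium ion and excess Et3SiH traps it at low temperature before C3–H can be lost, so ring C and the C3 configuration are retained.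

Step 12
Reactants: 19 (3R)-5,7-bis(benzyloxy)-3-[3-(benzyloxy)-4,5-dimethoxyphenyl]-6-methoxychromane
Product: 20 (3R)-5,7-bis(benzyloxy)-3-[3-(benzyloxy)-4,5-dimethoxyphenyl]-6-methoxychroman-4-ol (mixture of C4 epimers)
Conditions: DDQ (1.2 equiv), CH2Cl2–pH 7 aqueous buffer, 0 °C
Reagents that add atoms: water, O
Why: DDQ benzylic oxidation by hydride abstraction, as practised at C4 of perbenzylated flavan-3-ols: only the C4 cation is stabilised by three ortho/para oxygens (O1, C5–O, C7–O), water should capture it mainly anti to the C3 aryl group, and the new C4 centre is erased in step 13.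

Step 13
Reactants: 20 (3R)-5,7-bis(benzyloxy)-3-[3-(benzyloxy)-4,5-dimethoxyphenyl]-6-methoxychroman-4-ol
Product: 21 (3R)-5,7-bis(benzyloxy)-3-[3-(benzyloxy)-4,5-dimethoxyphenyl]-6-methoxychroman-4-one
Conditions: Dess–Martin periodinane, pyridine, CH2Cl2, 0 °C to rt
Reagents that add atoms: none
Why: Dess–Martin oxidation of a secondary benzylic alcohol, whose pyridine-buffered, near-neutral medium neither ionises the acid-labile carbinol nor enolises the new ketone, so C3 is kept.

Step 14
Reactants: 21 (3R)-5,7-bis(benzyloxy)-3-[3-(benzyloxy)-4,5-dimethoxyphenyl]-6-methoxychroman-4-one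
Product: 22 (3R)-5,7-dihydroxy-3-(3-hydroxy-4,5-dimethoxyphenyl)-6-methoxychroman-4-one (CNP0258659.1)
Conditions: H2 (1 atm), 10% Pd/C, EtOAc, rt
Reagents that add atoms: none
Why: Catalytic hydrogenolysis removes the three aryl benzyl ethers under neutral conditions, the electron-rich vinylogous-ester-like C4 ketone resists hydrogenation, and without acid or base C3 is not enolised.

Compound list
1 | methyl 3,5-dihydroxy-4-methoxybenzoate | COC(=O)c1cc(O)c(OC)c(O)c1 | starting material
2 | methyl 3,5-bis(benzyloxy)-4-methoxybenzoate | COC(=O)c1cc(OCc2ccccc2)c(OC)c(OCc2ccccc2)c1 | intermediate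
3 | [3,5-bis(benzyloxy)-4-methoxyphenyl]methanol | OCc1cc(OCc2ccccc2)c(OC)c(OCc2ccccc2)c1 | intermediate
4 | 3,5-bis(benzyloxy)-4-methoxybenzaldehyde | O=Cc1cc(OCc2ccccc2)c(OC)c(OCc2ccccc2)c1 | intermediate
5 | 3,5-bis(benzyloxy)-4-methoxyphenyl formate (not isolated) | O=COc1cc(OCc2ccccc2)c(OC)c(OCc2ccccc2)c1 | intermediate
6 | 3,5-bis(benzyloxy)-4-methoxyphenol | Oc1cc(OCc2ccccc2)c(OC)c(OCc2ccccc2)c1 | intermediate
7 | formaldehyde | C=O | starting material
8 | sodium p-toluenesulfinate | Cc1ccc(cc1)S(=O)[O-].[Na+] | starting material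
9 | 3,5-bis(benzyloxy)-4-methoxy-2-(tosylmethyl)phenol | COc1c(OCc2ccccc2)cc(O)c(CS(=O)(=O)c2ccc(C)cc2)c1OCc1ccccc1 | intermediate
10 | 3-hydroxy-4,5-dimethoxybenzaldehyde | COc1cc(C=O)cc(O)c1OC | starting material
11 | 3-(benzyloxy)-4,5-dimethoxybenzaldehyde | COc1cc(C=O)cc(OCc2ccccc2)c1OC | intermediate
12 | 1-(benzyloxy)-2,3-dimethoxy-5-(2-methoxyethenyl)benzene (E/Z mixture) | COC=Cc1cc(OC)c(OC)c(OCc2ccccc2)c1 | intermediate
13 | [3-(benzyloxy)-4,5-dimethoxyphenyl]acetaldehyde (not isolated) | O=CCc1cc(OC)c(OC)c(OCc2ccccc2)c1 | intermediate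
14 | [3-(benzyloxy)-4,5-dimethoxyphenyl]acetic acid | COc1cc(CC(=O)O)cc(OCc2ccccc2)c1OC | intermediate
15 | [3-(benzyloxy)-4,5-dimethoxyphenyl]acetic pivalic anhydride (not isolated) | COc1cc(CC(=O)OC(=O)C(C)(C)C)cc(OCc2ccccc2)c1OC | intermediate
16 | 3,5-bis(benzyloxy)-4-methoxy-6-methylidenecyclohexa-2,4-dien-1-one (o-quinone methide, not isolated) | C=C1C(=O)C=C(OCc2ccccc2)C(OC)=C1OCc1ccccc1 | intermediate
17 | (3R)-5,7-bis(benzyloxy)-3-[3-(benzyloxy)-4,5-dimethoxyphenyl]-6-methoxychroman-2-one | COc1cc([C@H]2Cc3c(OCc4ccccc4)c(OC)c(OCc4ccccc4)cc3OC2=O)cc(OCc4ccccc4)c1OC | intermediate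
18 | (3R)-5,7-bis(benzyloxy)-3-[3-(benzyloxy)-4,5-dimethoxyphenyl]-6-methoxychroman-2-ol (C2 anomers) | COc1cc([C@H]2Cc3c(OCc4ccccc4)c(OC)c(OCc4ccccc4)cc3OC2O)cc(OCc4ccccc4)c1OC | intermediate
19 | (3R)-5,7-bis(benzyloxy)-3-[3-(benzyloxy)-4,5-dimethoxyphenyl]-6-methoxychromane | COc1cc([C@H]2Cc3c(OCc4ccccc4)c(OC)c(OCc4ccccc4)cc3OC2)cc(OCc4ccccc4)c1OC | intermediate
20 | (3R)-5,7-bis(benzyloxy)-3-[3-(benzyloxy)-4,5-dimethoxyphenyl]-6-methoxychroman-4-ol (C4 epimers) | COc1cc([C@@H]2COc3cc(OCc4ccccc4)c(OC)c(OCc4ccccc4)c3C2O)cc(OCc4ccccc4)c1OC | intermediate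
21 | (3R)-5,7-bis(benzyloxy)-3-[3-(benzyloxy)-4,5-dimethoxyphenyl]-6-methoxychroman-4-one | COc1cc([C@@H]2COc3cc(OCc4ccccc4)c(OC)c(OCc4ccccc4)c3C2=O)cc(OCc4ccccc4)c1OC | intermediate
22 | (3R)-5,7-dihydroxy-3-(3-hydroxy-4,5-dimethoxyphenyl)-6-methoxychroman-4-one | COc1cc([C@@H]2COc3cc(O)c(OC)c(O)c3C2=O)cc(O)c1OC | target

Total step count: 14 (five for the ring A fragment, three for the ring B fragment, six from the annulation onward).
Longest linear sequence: 11 (steps 1–5 and 9–14).

Steps most likely to fail

1. Step 9.
- **What may go wrong:** facial discrimination on the enolate may be incomplete. The C3 configuration may also erode afterwards through amine-mediated enolisation of the α-aryl aryl ester.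
- **Fallback:** the stereochemical burden moves from the C–C bond formation to a late dynamic kinetic resolution. Material of insufficient enantiopurity is carried through steps 10–13, and the fallback sets out from ketone 21.
- A Noyori-type asymmetric transfer hydrogenation follows (RuCl[(R,R)-TsDPEN](p-cymene), HCO2H–Et3N, EtOAc, 40 °C). Triethylamine equilibrates C3 through the enol while the catalyst fixes C4 as R. It reduces faster the enantiomer whose C3 aryl group lies opposite the incoming hydride.
- This should give the cis-(3R,4R)-chroman-4-ol F1. Oxidation under the conditions of step 13 returns to the route at 21 as a single enantiomer.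

2. Step 12.
- **What may go wrong:** the C4 cation may lose the C3 proton to give the conjugated alkene. It may also attack C8 of a second molecule.
- **Fallback:** the elimination is accepted and C4–O is made by alkene functionalisation instead of C–H oxidation. The fallback sets out from 19.
- DDQ in dry dioxane should give the achiral isoflav-3-ene F2. BH3·SMe2 adds syn with boron on the less hindered C4 to give the trans-alkylborane F3. Alkaline hydrogen peroxide converts this with retention into the racemic trans-chroman-4-ol F4.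
- Dess–Martin periodinane with pyridine then gives the racemic chroman-4-one F5. The transfer hydrogenation with dynamic kinetic resolution described for step 9 (through F1), followed by reoxidation, comes back to the route at 21.

3. Step 11.
- **What may go wrong:** the oxocarbenium ion may lose the C3 proton, and enol ether formation with re-protonation would scramble C3. The lactol may also open to the α-aryl aldehyde and be over-reduced.
- **Fallback:** no cation is formed next to C3, at the price of opening and re-closing O1–C2. The fallback sets out from lactone 17.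
- LiAlH4 in THF at 0 °C should give the (2R)-phenol-alcohol F6. An intramolecular Mitsunobu etherification (PPh3, DIAD, THF, 0 °C), which touches only the primary carbinol carbon, comes back to the route at 19.

Further compounds
F1 | step 9 | (3R,4R)-5,7-bis(benzyloxy)-3-[3-(benzyloxy)-4,5-dimethoxyphenyl]-6-methoxychroman-4-ol (cis) | COc1cc([C@@H]2COc3cc(OCc4ccccc4)c(OC)c(OCc4ccccc4)c3[C@@H]2O)cc(OCc4ccccc4)c1OC
F2 | step 12 | 5,7-bis(benzyloxy)-3-[3-(benzyloxy)-4,5-dimethoxyphenyl]-6-methoxy-2H-chromene (isoflav-3-ene) | COc1cc(C2=Cc3c(OCc4ccccc4)c(OC)c(OCc4ccccc4)cc3OC2)cc(OCc4ccccc4)c1OC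
F3 | step 12 | trans-{5,7-bis(benzyloxy)-3-[3-(benzyloxy)-4,5-dimethoxyphenyl]-6-methoxychroman-4-yl}borane (racemic, one enantiomer drawn, not isolated) | COc1cc([C@@H]2COc3cc(OCc4ccccc4)c(OC)c(OCc4ccccc4)c3[C@H]2B)cc(OCc4ccccc4)c1OC
F4 | step 12 | trans-5,7-bis(benzyloxy)-3-[3-(benzyloxy)-4,5-dimethoxyphenyl]-6-methoxychroman-4-ol (racemic, one enantiomer drawn) | COc1cc([C@@H]2COc3cc(OCc4ccccc4)c(OC)c(OCc4ccccc4)c3[C@H]2O)cc(OCc4ccccc4)c1OC
F5 | step 12 | 5,7-bis(benzyloxy)-3-[3-(benzyloxy)-4,5-dimethoxyphenyl]-6-methoxychroman-4-one (racemic) | COc1cc(C2COc3cc(OCc4ccccc4)c(OC)c(OCc4ccccc4)c3C2=O)cc(OCc4ccccc4)c1OC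
F6 | step 11 | (2R)-2-[3-(benzyloxy)-4,5-dimethoxyphenyl]-3-[2,4-bis(benzyloxy)-6-hydroxy-3-methoxyphenyl]propan-1-ol | COc1cc([C@H](CO)Cc2c(O)cc(OCc3ccccc3)c(OC)c2OCc2ccccc2)cc(OCc2ccccc2)c1OC
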